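All runs were computed with constants of no real substance; noise was put on by code.

The green flask at 80 °C reaches 27.0% of left-handed product in half the time the grey run at 65 °C needs for 28.1%, yet their last readings lie close together: 45.3% at 12.0 min and 46.7% at 25.0 min.

| setting | green | grey | flask |
|---|---|---|---|
| left-handed substrate | 0.073 M | 0.073 M | 0.073 M |
| right-handed substrate | 0.073 M | 0.073 M | 0.073 M |
| partner | 0.0876 M | 0.0876 M | 0.0876 M |
| catalyst | 36 µM | 36 µM | 36 µM |
| temperature | 80 °C | 65 °C | 80 °C |
| remark | the very flask that is asked about, followed so far | run made earlier |  |
| time |  |  | 20 min |

| green: time / min | green: left-handed product / % | grey: time / min | grey: left-handed product / % |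
|---|---|---|---|
| 1.00 | 17.9 | 2.00 | 19.4 |
| 1.33 | 21.1 | 3.00 | 24.8 |
| 2.00 | 27.0 | 4.00 | 28.1 |
| 3.00 | 32.7 | 6.00 | 34.3 |
| 5.00 | 38.6 | 10.0 | 39.4 |
| 8.00 | 43.4 | 15.0 | 43.7 |
| 12.0 | 45.3 | 25.0 | 46.7 |

(readings scatter by 0.5 percentage points)

- dusk: at 20 min raise the temperature by 20 K, then wait 20 min
- noon: at 20 min add catalyst, 50.0% of the amount charged, then wait 20 min
- winter: at 20 min add partner, 50.0% of the amount charged, then wait 20 min
- spring: at 20 min take out 90% of the left-handed product then present, then wait 20 min
- dawn: change nothing and wait 20 min more

- left-handed product, in percent of the left-handed substrate and right-handed substrate together first charged, at 20 min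
- the remedy with the largest gain of left-handed product, or "none" below 2 percentage points (dusk / noon / winter / spring / dawn / none)
- left-handed product present, with what was taken out counted in, in percent of the left-handed substrate and right-handed substrate together first charged, after dusk
- left-handed product present, with what was taken out counted in, in percent of the left-handed substrate and right-handed substrate together first charged, after winter

- catalyst is single-handed; left-handed substrate and right-handed substrate are mirror images of each other, charged as a racemate, each of them at the stated concentration
- removed left-handed product is counted in
- additions bring no volume worth counting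

Ines and Tom disagree about what the green flask holds at 20 min, and whether any remedy can then gain 2 percentage points.

Ines holds fixed the height, which heat seems not to move. If one partner goes with one left-handed substrate and the right-handed substrate stays out, the ceiling is the smaller of c(left-handed substrate) and c(partner), taken over both substrates charged: 50.0%. In the green flask the left-handed substrate is the limiting reagent, since its 0.073 M is less than the 0.0876 M of partner.

On her view a remedy gains out of the room under that ceiling. By the green readings the room went from 6.6 points at 8.00 min to 4.7 points at 12.0 min, a factor of 0.712. Two more such steps leave 2.4 points, so her own reckoning is 47.6% at 20 min.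

Tom watches the pace instead. The green readings gained 4.8 points in 3.00 min, then 1.9 points in 4.00 min, so the gain per minute fell to 0.297 of what it was. If that continues, his own reckoning for the green flask is 46.0% at 20 min, with 4 points of room for heat to collect, more than 2 points. Ines answers that a difference of two readings scatters by 0.71 points, a third of that last gain.

The forecast takes her side, though higher than her reckoning: 48.1%, best none, 49.7% after dusk and 49.8% after winter, with “only about 2% left to gain”.

The simulation gives 48.1%, best none, 49.9% after dusk and 50.0% after winter, from these steps:

    partner + catalyst + left-handed substrate → catalyst + left-handed product (k = 2800 L² mol⁻² s⁻¹, Ea = 36.0 kJ mol⁻¹)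
    partner + catalyst + right-handed substrate → catalyst + right-handed product (k = 22.0 L² mol⁻² s⁻¹, Ea = 50.0 kJ mol⁻¹)
    (constants at 80 °C)

The ceiling of 50.0% leaves the asked flask at 20 min room of 1.9 points, less than 2 points, and winter's 1.9 points is the largest gain. Tom's view has its region earlier: in the asked flask the answer moves 5 points on looking at 8.29 min. In the neighbour flask with 0.035 M of partner, the smaller charge, the same rule gives 24.0%, and that flask stands at 23.6% with 0.48% of its partner left.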